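## The problem

Compound 32 is the vanillate of a daucane-type triol, a cyclopentane (C1–C5) trans-fused through C1 and C5 to a cycloheptene (C1, C5–C10), in which C1 is the methyl-bearing quaternary fusion carbon, C4 the isopropyl carbinol, C5 the fusion CH, C6 the ester carbon, C7 the methylene, C8 the methyl carbinol and C9=C10 the cis-alkene. Five stereocentres (1R,4R,5S,6S,8R) must be set. C1, C5, C6 and C4 are contiguous, so C1 can steer C5 (entry anti to the larger C1 substituent) and C5 can steer C6 (closed aldol transition state) and C4 (attack anti to the C5 branch), whereas C8 is insulated from them and needs reagent control. The fragile parts are the tertiary allylic alcohol at C8 (ionisation and allylic transposition under acid), the tertiary C4 carbinol (dehydration), the hindered secondary ester beside a free phenol, and a cis-alkene flanked by two fully substituted carbons. Closing a seven-membered ring on a trans-fused, crowded framework is the entropic problem. The feature that opens a direct answer is that C8 is a tertiary allylic carbinol bonded to the C7 methylene, whose other neighbour is the oxygen-bearing C6. A stereodefined C8 carbamate on the C1 arm can therefore act as a carbenoid and a C7 boronic ester on the C5 arm as its partner, and joining them forms C7–C8, closes the ring and leaves boron at C8 where the hydroxyl is needed.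

## Retrosynthesis

The ester is cut first. Target 32 comes from acetate 31 by aminolysis, and 31 from triol 27 and 4-acetoxy-3-methoxybenzoic acid 29 (made from vanillic acid 28). Acylating last keeps the aryl ester out of every organometallic step. It needs no differentiated O6 protecting group because 27 has one secondary hydroxyl beside two tertiary ones. The forward step must acylate O6 only.

Triol 27 is disilyl ether 26 without its silicon, and 26 is the oxidation product of tertiary allylic boronic ester 25. Exchanging C8–O for C8–B costs no complexity and turns the remote tertiary carbinol into the natural product of a 1,2-metallate shift. The oxidation must proceed with retention and without allylic transposition.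

In 25 the C7–C8 bond is cut, which opens the seven-membered ring to monocyclic carbamate boronate 22. Cutting C9=C10 (metathesis) or C8–C9 (vinyl metal plus ketone) would also open the ring, but each would leave C8 to a separate step or to substrate control. The C7–C8 cut lets the 8S carbamate dictate C8 during ring closure. The forward reaction must lithiate C8 in the presence of boron, capture boron at C8 and not C10, and migrate C7. O4 is carried as a triethylsilyl ether, because a bulkier silyl group cannot be expected to go onto so crowded a tertiary carbinol.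

Carbamate 22 is the Lindlar product of propargylic carbamate 21, which comes from alcohol 20. The C8–C9 bond of 20 is cut to alkyne 17 and acetaldehyde 18. The alkyne gives the cis-alkene reliably, and the alkynylation is catalyst-controlled, as it must be for a centre this far from the ring.

Alkyne 17 is the one-carbon homologue of aldehyde 16, and 16 is the ozonolysis product of vinyl compound 14 (through ozonide 15). The vinyl group is a deliberate placeholder: it should survive the copper-catalysed borylation, whereas an alkyne would not.

Disilyl ether 14 comes from diol boronate 13. The C7–B bond of 13 is cut to epoxide 12 and bis(pinacolato)diboron 11, and 12 is the ring-closed form of chlorohydrin 10. Epoxide opening puts boron on C7 next to an oxygenated carbon without an eliminable organometallic and leaves C6 untouched.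

Diol 10 loses its isopropyl group to give ketone 9 (cut C4–isopropyl). Ketone 9 is the protodesilylated form of aldol 8. The silicon in 8 is kept until the aldol is done because it supplies the steric bias at C1.

Aldol 8 is cut at C5–C6 to silyl enol ether 4 and chloroacetaldehyde 5, by way of enolates 6 and 7. One bond sets C5 and C6 and brings in C7 with its leaving group. The forward reaction must be anti-selective and must occur on the face away from the silylvinyl group.

Silyl enol ether 4 is cut at C1–C10 to 3-methylcyclopent-2-en-1-one 1 and ethynyltrimethylsilane 2. The forward step is a catalytic enantioselective conjugate addition whose aluminium enolate 3 is silylated, so that the enolate stays on the hindered C5 side.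

## Roads not taken

Alternative 1: The seven-membered ring is cut into a four-carbon piece (C8–C9–C10–C1) and a three-carbon piece (C5–C6–C7) across C7–C8 and C5–C1. Forward, 2,5-dimethylfuran A1 and 1,1,3-trichloroacetone A2 are joined by an oxyallyl-type (4+3) cycloaddition under NaOCH2CF3 in CF3CH2OH. A Zn–Cu couple in the same flask then removes the chlorines to give oxygen-bridged cycloheptenone A3.
- Merits: one operation from the bulk chemicals A1 and A2 gives the cycloheptene with the C9=C10 alkene, the C6 carbonyl, both methyl groups and the C8 oxygen. The cycloaddition is thoroughly established, which step 12 is not.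
- Weak points: A3 is meso, so a desymmetrisation is needed. C1 of 32 carries no oxygen, so one of two initially equivalent bridgehead C–O bonds must be exchanged for the C1–C2 bond at a quaternary centre, by an allylic substitution that can equally deliver the carbon to C9. The cyclopentane must then be grown across C1–C5 onto a finished ring with trans fusion, and C4 and C6 are set late on a mobile bicycle.
- Comparison: in precedent and cost of the key step this road is better. The chosen plan sets against it that no C–O bond is replaced at a quaternary carbon, that every stereocentre is fixed by relay or reagent before or in the ring closure, and that few operations follow the key step.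

Alternative 2: C1–C10 and C5–C6 are cut with no ring closure. Enone 1 receives a (Z)-2-silylvinyl group from alane A4 under Cu(OTf)2 and a chiral N-heterocyclic carbene, and an aldol at C5 with ketal aldehyde A5 follows in the same flask. The product is anti-aldol A6, with C1, C5 and C6 set and all ring carbons present.
- Merits: three stereocentres and two C–C bonds in one flask. At the front it is shorter than the chosen route, which uses a two-stage relative of the same logic (steps 1 and 2).
- Weak points: hydroalumination of an ethynylsilane normally places aluminium on the silicon-bearing carbon, so A4 is not the isomer that forms by itself. Aluminium enolates are sluggish toward aldehydes, and A5 is an enolisable β-ketal aldehyde. Above all, the ring must then be closed from A6 at C8–C9 by adding a vinyl metal to the C8 methyl ketone, which leaves the remote C8 carbinol to the conformational bias of a seven-membered cyclisation.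
- Comparison: better opening, weaker ending. The chosen plan pays extra early steps and an unproven key step, but it sets C8 stereospecifically from an enantioenriched carbamate.

Alternative 3: The ring is cut at C6–C7. Forward, catalytic CrCl3 is reduced at the cathode to divalent chromium (DMF, Me3SiCl, sacrificial aluminium anode). Divalent chromium metalates the allylic bromide of dienyl bromide A7, and the allylic carbon then adds to the C6 aldehyde of the same molecule, closing the ring to methylidene diol A8.
- Merits: chromium-mediated allylations of aldehydes are chemoselective, tolerate free hydroxyls and are a proven way to close medium rings. The ring closure is much closer to known practice than step 12.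
- Weak points: C6 is set by substrate control in a seven-membered transition state. C8 is left in A8 as an exocyclic methylidene conjugated with C9=C10, and turning it into the methyl carbinol needs a Markovnikov hydration of one alkene of a diene with control of site (C8 against C10) and of face.
- Comparison: the ring closure is safer, but the C8 problem is only postponed to a step with no evident control element. The chosen plan makes C8 in the ring-closing event.

Key step: step 12

Remark: C-labels and their CIP descriptors follow the numbering of the first section; the sense of induction in the two catalyst-controlled steps (1 and 9) is assumed to be set by the choice of ligand enantiomer.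

Step 1
Reactants: 1 3-methylcyclopent-2-en-1-one; 2 ethynyltrimethylsilane
Product: 4 trimethyl({(3S)-3-methyl-3-[1-(trimethylsilyl)ethenyl]cyclopent-1-en-1-yl}oxy)silane, via aluminium enolate 3 (not isolated)
Conditions: 2, i-Bu2AlH, hexane, 55 °C; then 1, Cu(OTf)2 (5 mol %), chiral sulfonate-bearing imidazolinium salt (NHC precursor, 5 mol %), THF, −78 → −15 °C; then TMSOTf, −78 → 0 °C
Reagents that add atoms: trimethylsilyl trifluoromethanesulfonate, C[Si](C)(C)OS(=O)(=O)C(F)(F)F
Why: Copper-catalysed enantioselective conjugate addition of a silyl-substituted vinylaluminium (from hydroalumination of 2, aluminium on the silicon-bearing carbon) to a β-substituted cyclopentenone is an established route to all-carbon quaternary centres, and the NHC ligand sets C1. O-Silylation of aluminium enolate 3 fixes the enolate on the C5 side for step 2.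

Step 2
Reactants: 4 silyl enol ether; 5 chloroacetaldehyde
Product: 8 (2S,3S)-2-[(1R)-2-chloro-1-hydroxyethyl]-3-methyl-3-[1-(trimethylsilyl)ethenyl]cyclopentan-1-one, via lithium enolate 6 (not isolated), via boron enolate 7 (not isolated)
Conditions: MeLi, THF, 0 °C; (c-Hex)2BCl, −78 °C; 5 (anhydrous, freshly distilled), −78 → −20 °C; pH 7 buffer, MeOH, H2O2, 0 °C
Reagents that add atoms: none
Why: Methyllithium cleaves the silyl enol ether to regiodefined enolate 6, boron exchange gives the ring-constrained (E)-enol borinate 7, and the chair Zimmerman–Traxler aldol of (E)-boron enolates is anti-selective, which is the C5/C6 relation required. The aldehyde should enter C5 on the face away from the bulky 1-silylvinyl group, so the new chain ends cis to the C1 methyl.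

Step 3
Reactants: 8 silylvinyl aldol
Product: 9 (2S,3R)-2-[(1R)-2-chloro-1-hydroxyethyl]-3-ethenyl-3-methylcyclopentan-1-one
Conditions: TFA, CH2Cl2, 0 → 23 °C; aq. NaHCO3
Reagents that add atoms: none
Why: Acid protodesilylation of a 1,1-disubstituted vinylsilane (ipso protonation, β-silyl cation, loss of silicon) unmasks the vinyl group once silicon has served as the face-blocking group. The aldol should survive because its carbinol carbon bears an electron-poor chloromethyl group and cannot ionise, and short exposure at low temperature limits enolisation toward C5.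

Step 4
Reactants: 9 vinyl aldol
Product: 10 (1R,2S,3R)-2-[(1R)-2-chloro-1-hydroxyethyl]-3-ethenyl-3-methyl-1-(propan-2-yl)cyclopentan-1-ol
Conditions: i-PrMgCl (3.5 equiv), CeCl3 (3.5 equiv), THF, −78 °C; AcOH/THF quench at −78 °C
Reagents that add atoms: isopropylmagnesium chloride, CC(C)[Mg]Cl
Why: Organocerium reagents add to hindered, enolisable ketones with little enolisation or reduction and tolerate a free β-hydroxyl (the first equivalent forms the alkoxide, which chelates the ketone). Attack on C4 anti to the C5 side chain should place isopropyl trans and hydroxyl cis to that chain.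

Step 5
Reactants: 10 chlorohydrin diol; 11 bis(pinacolato)diboron
Product: 13 (1R,2S,3R)-3-ethenyl-2-[(1S)-1-hydroxy-2-(4,4,5,5-tetramethyl-1,3,2-dioxaborolan-2-yl)ethyl]-3-methyl-1-(propan-2-yl)cyclopentan-1-ol, via epoxide 12 (not isolated)
Conditions: LiOt-Bu (1.1 equiv), THF, 0 °C; then 11 (1.5 equiv), CuCl (10 mol %), LiOt-Bu (20 mol %), MeOH (2 equiv), 0 → 23 °C
Reagents that add atoms: none
Why: The more acidic chlorohydrin hydroxyl closes terminal epoxide 12 (Williamson closure, C6 untouched), and copper-catalysed borylative opening of terminal epoxides is SN2 at the CH2 terminus, so the β-hydroxy boronic ester keeps its C6 configuration. A monosubstituted alkene on a quaternary carbon should be inert to boryl-copper under these ligand-free conditions, which is why the C1 arm is carried as vinyl.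

Step 6
Reactants: 13 diol boronate
Product: 14 (1R,2S,3R)-3-ethenyl-3-methyl-1-(propan-2-yl)-2-[(1S)-2-(4,4,5,5-tetramethyl-1,3,2-dioxaborolan-2-yl)-1-(triethylsilyloxy)ethyl]-1-(triethylsilyloxy)cyclopentane
Conditions: TESOTf (3 equiv), 2,6-lutidine, CH2Cl2, −78 → 23 °C
Reagents that add atoms: triethylsilyl trifluoromethanesulfonate, CC[Si](CC)(CC)OS(=O)(=O)C(F)(F)F
Why: A silyl triflate with 2,6-lutidine silylates secondary and hindered tertiary alcohols alike. Capping both hydroxyls removes the acidic protons and the O4-to-boron chelation that would quench the boronic ester in step 12.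

Step 7
Reactants: 14 vinyl disilyl ether
Product: 16 (1S,2S,3R)-1-methyl-3-(propan-2-yl)-2-[(1S)-2-(4,4,5,5-tetramethyl-1,3,2-dioxaborolan-2-yl)-1-(triethylsilyloxy)ethyl]-3-(triethylsilyloxy)cyclopentane-1-carbaldehyde, via ozonide 15 (not isolated)
Conditions: O3, CH2Cl2, −78 °C; then PPh3, −78 → 23 °C
Reagents that add atoms: ozone, O=[O+][O-]
Why: Ozonolysis with reductive work-up cleaves the only alkene; alkyl pinacol boronates and silyl ethers are inert to ozone at −78 °C, and the aldehyde formed is non-enolisable.

Step 8
Reactants: 16 aldehyde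
Product: 17 (1R,2S,3S)-3-ethynyl-3-methyl-1-(propan-2-yl)-2-[(1S)-2-(4,4,5,5-tetramethyl-1,3,2-dioxaborolan-2-yl)-1-(triethylsilyloxy)ethyl]-1-(triethylsilyloxy)cyclopentane
Conditions: dimethyl (1-diazo-2-oxopropyl)phosphonate, K2CO3, MeOH, 0 → 23 °C
Reagents that add atoms: dimethyl (1-diazo-2-oxopropyl)phosphonate (Ohira–Bestmann reagent), CC(=O)C(=[N+]=[N-])P(=O)(OC)OC
Why: Seyferth–Gilbert homologation with the Ohira–Bestmann reagent converts aldehydes into terminal alkynes under carbonate/methanol conditions that spare silyl ethers and the boronic ester. No organolithium, which would add to boron, is involved.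

Step 9
Reactants: 17 alkyne; 18 acetaldehyde
Product: 20 (2S)-4-[(1S,2S,3R)-1-methyl-3-(propan-2-yl)-2-[(1S)-2-(4,4,5,5-tetramethyl-1,3,2-dioxaborolan-2-yl)-1-(triethylsilyloxy)ethyl]-3-(triethylsilyloxy)cyclopentyl]but-3-yn-2-ol, via zinc alkynylide 19 (not isolated)
Conditions: Me2Zn (3 equiv), ProPhenol ligand (20 mol %, enantiomer giving the 2S carbinol), Ph3P=O (40 mol %), toluene, 0 → 23 °C; then 18 (5 equiv, slow addition), 0 → 4 °C; aq. NH4Cl
Reagents that add atoms: none
Why: Zinc–ProPhenol-catalysed alkynylation adds zinc alkynylides to aldehydes, acetaldehyde included when it is added slowly, with catalyst control of the new carbinol. That control is needed because C8 is insulated from the ring stereocentres, and dimethylzinc does not transmetalate a pinacol boronate.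

Step 10
Reactants: 20 propargylic alcohol
Product: 21 (2S)-4-[(1S,2S,3R)-1-methyl-3-(propan-2-yl)-2-[(1S)-2-(4,4,5,5-tetramethyl-1,3,2-dioxaborolan-2-yl)-1-(triethylsilyloxy)ethyl]-3-(triethylsilyloxy)cyclopentyl]but-3-yn-2-yl N,N-di(propan-2-yl)carbamate
Conditions: i-Pr2NCOCl, pyridine, DMAP (cat.), 80 °C
Reagents that add atoms: N,N-diisopropylcarbamoyl chloride, CC(C)N(C(C)C)C(Cl)=O
Why: O-Carbamoylation of a secondary propargylic alcohol with the carbamoyl chloride in hot pyridine is the standard entry to lithiation-ready N,N-diisopropylcarbamates; the C8–O bond is not broken.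

Step 11
Reactants: 21 propargylic carbamate
Product: 22 (2S,3Z)-4-[(1R,2S,3R)-1-methyl-3-(propan-2-yl)-2-[(1S)-2-(4,4,5,5-tetramethyl-1,3,2-dioxaborolan-2-yl)-1-(triethylsilyloxy)ethyl]-3-(triethylsilyloxy)cyclopentyl]but-3-en-2-yl N,N-di(propan-2-yl)carbamate
Conditions: H2 (1 atm), Pd/CaCO3 poisoned with Pb(OAc)2 (Lindlar catalyst), quinoline, EtOAc, 23 °C
Reagents that add atoms: none
Why: Lindlar semihydrogenation gives the cis-alkene by syn delivery of hydrogen, and allylic carbamates are not hydrogenolysed under these conditions. The Z geometry is what later brings C8 within reach of boron.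

Step 12
Reactants: 22 (Z)-allylic carbamate boronate
Product: 25 2-[(3R,3aS,4S,6S,8aR)-6,8a-dimethyl-3-(propan-2-yl)-3,4-bis(triethylsilyloxy)-1,2,3,3a,4,5,6,8a-octahydroazulen-6-yl]-4,4,5,5-tetramethyl-1,3,2-dioxaborolane, via lithiated carbamate 23 (not isolated), via cyclic boronate 24 (not isolated)
Conditions: LiTMP (1.3 equiv), THF (0.01 M), −78 °C; then MgBr2·OEt2, −78 → 40 °C
Reagents that add atoms: none
Why: Proposed new method: LiTMP, a base too hindered to add to boron, should remove the C8 proton next to the carbamate oxygen (allylic, dipole-stabilised, carbonyl-directed) with retention to give 23, which is trapped at once, again with retention, by the tethered boronic ester to give eight-membered cyclic boronate 24; Lewis acid and warming then drive 1,2-migration of C7 from boron to C8 anti to the departing carbamate, forming C7–C8 with inversion. The closest known reaction type is the intermolecular lithiation–borylation of enantioenriched secondary allylic carbamates with pinacol boronic esters, which gives tertiary allylic boronic esters stereospecifically, together with in situ amide-base lithiation of carbamates in the presence of boronic esters; the ring-contracting intramolecular version has not been shown. The seven-membered carbocycle is not closed directly: the eight-membered boracycle closes by carbanion attack on trigonal boron, and the 1,2-shift then takes boron out of the ring path, contracting eight to seven. C8 is the only new stereocentre and is controlled by the 8S carbamate (retention, retention, inversion), so boron ends where the 8R hydroxyl is needed. The step needs boron capture at C8 and not at C10: C10 is neopentylic, lithium is held at C8 by the carbamate carbonyl, and a C10-bound boronate has no leaving group and can only revert. It also needs the C7–B bond and not a pinacol oxygen to migrate, which MgBr2 favours, and the β-silyloxy group to stay in place, which its poor leaving ability makes likely. The Z-alkene and the vicinal attachment of both arms to C1 and C5 keep the reacting ends close, and high dilution suppresses intermolecular capture.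

Step 13
Reactants: 25 tertiary allylic boronic ester
Product: 26 (3R,3aS,4S,6R,8aR)-6,8a-dimethyl-3-(propan-2-yl)-3,4-bis(triethylsilyloxy)-1,2,3,3a,4,5,6,8a-octahydroazulen-6-ol
Conditions: H2O2 (30% aq.), NaOH (2 M aq.), THF, 0 → 23 °C
Reagents that add atoms: hydrogen peroxide, OO
Why: Basic hydrogen peroxide oxidises boronic esters by 1,2-migration of carbon from boron to oxygen with retention, tertiary allylic ones included, and without allylic transposition; triethylsilyl ethers survive.

Step 14
Reactants: 26 disilyl ether
Product: 27 (3R,3aS,4S,6R,8aR)-6,8a-dimethyl-3-(propan-2-yl)-1,2,3,3a,4,5,6,8a-octahydroazulene-3,4,6-triol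
Conditions: TBAF, THF, 23 → 40 °C
Reagents that add atoms: none
Why: Fluoride cleaves both triethylsilyl ethers under basic, non-ionising conditions, which spares the acid-labile tertiary allylic alcohol.

Step 15
Reactants: 28 vanillic acid
Product: 29 4-acetoxy-3-methoxybenzoic acid
Conditions: Ac2O, pyridine, 23 °C; then H2O
Reagents that add atoms: acetic anhydride, CC(=O)OC(C)=O
Why: Acetylation masks the phenol for the coupling; any mixed anhydride at the carboxyl group is hydrolysed in the aqueous work-up.

Step 16
Reactants: 27 triol; 29 4-acetoxy-3-methoxybenzoic acid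
Product: 31 (3R,3aS,4S,6R,8aR)-3,6-dihydroxy-6,8a-dimethyl-3-(propan-2-yl)-1,2,3,3a,4,5,6,8a-octahydroazulen-4-yl 4-acetoxy-3-methoxybenzoate, via acid chloride 30 (not isolated)
Conditions: (COCl)2, DMF (cat.), CH2Cl2, 0 → 23 °C; then 27, Et3N, DMAP, CH2Cl2, 0 → 23 °C
Reagents that add atoms: none
Why: Acid chloride 30 with DMAP should acylate the only secondary hydroxyl; the two tertiary hydroxyls do not compete, as is general for daucane 4,6-diols, which are esterified at O6 with the tertiary hydroxyl free. C6 keeps its configuration because its C–O bond is not broken.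

Step 17
Reactants: 31 acetate
Product: 32 (3R,3aS,4S,6R,8aR)-3,6-dihydroxy-6,8a-dimethyl-3-(propan-2-yl)-1,2,3,3a,4,5,6,8a-octahydroazulen-4-yl 4-hydroxy-3-methoxybenzoate
Conditions: pyrrolidine, CH2Cl2, 0 → 23 °C
Reagents that add atoms: none
Why: Aminolysis of an aryl acetate by pyrrolidine is far faster than attack on a hindered secondary alkyl benzoate, so the phenol is freed without touching the vanillate or inviting acyl migration.

## Compound list

1 | 3-methylcyclopent-2-en-1-one | CC1=CC(=O)CC1 | starting material
2 | ethynyltrimethylsilane | C#C[Si](C)(C)C | starting material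
3 | diisobutylaluminium (3S)-3-methyl-3-[1-(trimethylsilyl)ethenyl]cyclopent-1-en-1-olate | C=C([Si](C)(C)C)[C@@]1(C)CCC(O[Al](CC(C)C)CC(C)C)=C1 | intermediate
4 | trimethyl({(3S)-3-methyl-3-[1-(trimethylsilyl)ethenyl]cyclopent-1-en-1-yl}oxy)silane | C=C([Si](C)(C)C)[C@@]1(C)CCC(O[Si](C)(C)C)=C1 | intermediate
5 | chloroacetaldehyde | ClCC=O | starting material
6 | lithium (3S)-3-methyl-3-[1-(trimethylsilyl)ethenyl]cyclopent-1-en-1-olate | C=C([Si](C)(C)C)[C@@]1(C)CCC(O[Li])=C1 | intermediate
7 | dicyclohexyl({(3S)-3-methyl-3-[1-(trimethylsilyl)ethenyl]cyclopent-1-en-1-yl}oxy)borane | C=C([Si](C)(C)C)[C@@]1(C)CCC(OB(C2CCCCC2)C2CCCCC2)=C1 | intermediate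
8 | (2S,3S)-2-[(1R)-2-chloro-1-hydroxyethyl]-3-methyl-3-[1-(trimethylsilyl)ethenyl]cyclopentan-1-one | C=C([Si](C)(C)C)[C@@]1(C)CCC(=O)[C@@H]1[C@@H](O)CCl | intermediate
9 | (2S,3R)-2-[(1R)-2-chloro-1-hydroxyethyl]-3-ethenyl-3-methylcyclopentan-1-one | C=C[C@@]1(C)CCC(=O)[C@@H]1[C@@H](O)CCl | intermediate
10 | (1R,2S,3R)-2-[(1R)-2-chloro-1-hydroxyethyl]-3-ethenyl-3-methyl-1-(propan-2-yl)cyclopentan-1-ol | C=C[C@@]1(C)CC[C@@](O)(C(C)C)[C@@H]1[C@@H](O)CCl | intermediate
11 | bis(pinacolato)diboron | CC1(C)OB(OC1(C)C)B1OC(C)(C)C(C)(C)O1 | starting material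
12 | (1R,2S,3R)-3-ethenyl-3-methyl-2-[(2R)-oxiran-2-yl]-1-(propan-2-yl)cyclopentan-1-ol | C=C[C@@]1(C)CC[C@@](O)(C(C)C)[C@@H]1[C@@H]2CO2 | intermediate
13 | (1R,2S,3R)-3-ethenyl-2-[(1S)-1-hydroxy-2-(4,4,5,5-tetramethyl-1,3,2-dioxaborolan-2-yl)ethyl]-3-methyl-1-(propan-2-yl)cyclopentan-1-ol | C=C[C@@]1(C)CC[C@@](O)(C(C)C)[C@@H]1[C@@H](O)CB1OC(C)(C)C(C)(C)O1 | intermediate
14 | O4,O6-bis(triethylsilyl) ether of 13, (1R,4R,5S,6S) in route numbering | C=C[C@@]1(C)CC[C@@](O[Si](CC)(CC)CC)(C(C)C)[C@@H]1[C@@H](O[Si](CC)(CC)CC)CB1OC(C)(C)C(C)(C)O1 | intermediate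
15 | ozonide of 14 (1,2,4-trioxolan-3-yl group on C1, mixture at the trioxolane carbon) | C1(OCOO1)[C@@]2(C)CC[C@@](O[Si](CC)(CC)CC)(C(C)C)[C@@H]2[C@@H](O[Si](CC)(CC)CC)CB3OC(C)(C)C(C)(C)O3 | intermediate
16 | (1S,2S,3R)-1-methyl-3-(propan-2-yl)-2-[(1S)-2-(4,4,5,5-tetramethyl-1,3,2-dioxaborolan-2-yl)-1-(triethylsilyloxy)ethyl]-3-(triethylsilyloxy)cyclopentane-1-carbaldehyde | O=C[C@@]1(C)CC[C@@](O[Si](CC)(CC)CC)(C(C)C)[C@@H]1[C@@H](O[Si](CC)(CC)CC)CB1OC(C)(C)C(C)(C)O1 | intermediate
17 | C1-ethynyl analogue of 14, (1S,4R,5S,6S) in route numbering | C#C[C@@]1(C)CC[C@@](O[Si](CC)(CC)CC)(C(C)C)[C@@H]1[C@@H](O[Si](CC)(CC)CC)CB1OC(C)(C)C(C)(C)O1 | intermediate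
18 | acetaldehyde | CC=O | starting material
19 | methylzinc alkynylide of 17 | C[Zn]C#C[C@@]1(C)CC[C@@](O[Si](CC)(CC)CC)(C(C)C)[C@@H]1[C@@H](O[Si](CC)(CC)CC)CB1OC(C)(C)C(C)(C)O1 | intermediate
20 | (8S)-propargylic alcohol, (1S,4R,5S,6S,8S) in route numbering | O[C@@H](C)C#C[C@@]1(C)CC[C@@](O[Si](CC)(CC)CC)(C(C)C)[C@@H]1[C@@H](O[Si](CC)(CC)CC)CB1OC(C)(C)C(C)(C)O1 | intermediate
21 | (8S)-propargylic N,N-diisopropylcarbamate of 20 | CC(C)N(C(C)C)C(=O)O[C@@H](C)C#C[C@@]1(C)CC[C@@](O[Si](CC)(CC)CC)(C(C)C)[C@@H]1[C@@H](O[Si](CC)(CC)CC)CB1OC(C)(C)C(C)(C)O1 | intermediate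
22 | (8S,9Z)-allylic N,N-diisopropylcarbamate with C7 pinacol boronate, (1R,4R,5S,6S,8S) in route numbering | CC(C)N(C(C)C)C(=O)O[C@@H](C)/C=C\[C@@]1(C)CC[C@@](O[Si](CC)(CC)CC)(C(C)C)[C@@H]1[C@@H](O[Si](CC)(CC)CC)CB1OC(C)(C)C(C)(C)O1 | intermediate
23 | 8-lithio derivative of 22 (lithium in place of the C8 hydrogen, retention) | CC(C)N(C(C)C)C(=O)O[C@@]([Li])(C)/C=C\[C@@]1(C)CC[C@@](O[Si](CC)(CC)CC)(C(C)C)[C@@H]1[C@@H](O[Si](CC)(CC)CC)CB1OC(C)(C)C(C)(C)O1 | intermediate
24 | lithium salt of the eight-membered cyclic boronate (boron bonded to C7 and C8) | CC(C)N(C(C)C)C(=O)O[C@@]1(C)/C=C\[C@@]2(C)CC[C@@](O[Si](CC)(CC)CC)(C(C)C)[C@@H]2[C@@H](O[Si](CC)(CC)CC)C[B-]13OC(C)(C)C(C)(C)O3.[Li+] | intermediate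
25 | 2-[(3R,3aS,4S,6S,8aR)-6,8a-dimethyl-3-(propan-2-yl)-3,4-bis(triethylsilyloxy)-1,2,3,3a,4,5,6,8a-octahydroazulen-6-yl]-4,4,5,5-tetramethyl-1,3,2-dioxaborolane | CC[Si](CC)(CC)O[C@H]2C[C@@](C)(B4OC(C)(C)C(C)(C)O4)C=C[C@@]3(C)CC[C@@](O[Si](CC)(CC)CC)(C(C)C)[C@H]23 | intermediate
26 | (3R,3aS,4S,6R,8aR)-6,8a-dimethyl-3-(propan-2-yl)-3,4-bis(triethylsilyloxy)-1,2,3,3a,4,5,6,8a-octahydroazulen-6-ol | CC[Si](CC)(CC)O[C@H]2C[C@@](C)(O)C=C[C@@]3(C)CC[C@@](O[Si](CC)(CC)CC)(C(C)C)[C@H]23 | intermediate
27 | (3R,3aS,4S,6R,8aR)-6,8a-dimethyl-3-(propan-2-yl)-1,2,3,3a,4,5,6,8a-octahydroazulene-3,4,6-triol | O[C@H]2C[C@@](C)(O)C=C[C@@]3(C)CC[C@@](O)(C(C)C)[C@H]23 | intermediate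
28 | vanillic acid | COc1cc(C(=O)O)ccc1O | starting material
29 | 4-acetoxy-3-methoxybenzoic acid | COc1cc(C(=O)O)ccc1OC(C)=O | intermediate
30 | 4-acetoxy-3-methoxybenzoyl chloride | COc1cc(C(Cl)=O)ccc1OC(C)=O | intermediate
31 | (3R,3aS,4S,6R,8aR)-3,6-dihydroxy-6,8a-dimethyl-3-(propan-2-yl)-1,2,3,3a,4,5,6,8a-octahydroazulen-4-yl 4-acetoxy-3-methoxybenzoate | COc1cc(C(=O)O[C@H]2C[C@@](C)(O)C=C[C@@]3(C)CC[C@@](O)(C(C)C)[C@H]23)ccc1OC(C)=O | intermediate
32 | (3R,3aS,4S,6R,8aR)-3,6-dihydroxy-6,8a-dimethyl-3-(propan-2-yl)-1,2,3,3a,4,5,6,8a-octahydroazulen-4-yl 4-hydroxy-3-methoxybenzoate | COc1cc(C(=O)O[C@H]2C[C@@](C)(O)C=C[C@@]3(C)CC[C@@](O)(C(C)C)[C@H]23)ccc1O | target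

## Step count and least certain steps

Total steps: 17. Longest linear sequence: 16 (steps 1–14, 16 and 17; step 15 prepares acid 29).

Step 12 (key step).
- Most likely failure: slow or absent lithiation at C8. Allylic 1,3-strain in the Z-alkene, with quaternary C1 cis to C8, disfavours the conformer in which the C8–H bond overlaps the π-system. Base may then be consumed unproductively, or boron may be captured intermolecularly or reversibly at C10. Loss of silyloxide from the boronate by β-elimination is a second possibility.
- Fallback: it sets out from 14. (S,E)-Pent-3-en-2-yl N,N-diisopropylcarbamate F1 (from (S,E)-pent-3-en-2-ol and i-Pr2NCOCl in pyridine) is lithiated with s-BuLi/TMEDA in Et2O at −78 °C and treated with 14. MgBr2/MeOH and warming give tertiary allylic boronic ester F2, and NaOH/H2O2 gives dienol F3. Ring-closing metathesis with second-generation Hoveyda–Grubbs catalyst (loss of propene) returns to the route at 26.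
- This detour is known chemistry throughout and is shorter than steps 7–13. It keeps the C7–C8 disconnection and the boron-to-oxygen logic but gives up the ring-contracting event, closing the ring at C9=C10 instead.

Step 2.
- Most likely failure: incomplete anti selectivity, or sluggish addition at a neopentylic enolate carbon next to the quaternary C1 while the α-chloroaldehyde polymerises.
- Fallback: C6 is reset by reagent control. The material is taken through steps 3 and 4; the fallback sets out from 10 carried as its C6 mixture. Dess–Martin periodinane oxidises the secondary carbinol only, to chloromethyl ketone F4. Corey–Bakshi–Shibata reduction (oxazaborolidine enantiomer delivering the 6R chlorohydrin, BH3·SMe2, then MeOH) returns to the route at 10 as a single C6 isomer.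

Step 4.
- Most likely failure: enolisation or β-hydride reduction in place of addition at a ketone flanked by a branched α-carbon and a quaternary β-carbon, retro-aldol cleavage of the metal aldolate, or attack on the wrong face.
- Fallback: it sets out from 9. TESOTf/2,6-lutidine gives silyl ether F5, and i-PrMgCl/CeCl3 then adds to a non-chelating, non-retro-aldolising ketone to give tertiary alcohol F6. TBAF removes silicon, and the liberated alkoxide closes the epoxide, returning to the route at 12, which is then borylated as in the second half of step 5.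

Step 9.
- Most likely failure: low conversion, because the valuable alkyne must be the limiting partner while acetaldehyde self-condenses. Eroded catalyst control is also possible, and the C8 epimers would be hard to separate because C8 is remote.
- Fallback: it sets out from 17. Acyl Sonogashira coupling with acetyl chloride (PdCl2(PPh3)2, CuI, Et3N) gives ynone F7. Noyori asymmetric transfer hydrogenation (RuCl(p-cymene)[(S,S)-TsDPEN] or its enantiomer, whichever gives the 8S carbinol, i-PrOH) returns to the route at 20.

## Further compounds

F1 | step 12 | (S,E)-pent-3-en-2-yl N,N-diisopropylcarbamate | CC(C)N(C(C)C)C(=O)O[C@@H](C)/C=C/C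
F2 | step 12 | acyclic tertiary allylic boronic ester (C8 pinacol boronate bearing (E)-propenyl, C1 vinyl, O4 and O6 triethylsilyl ethers) | C=C[C@@]1(C)CC[C@@](O[Si](CC)(CC)CC)(C(C)C)[C@@H]1[C@@H](O[Si](CC)(CC)CC)C[C@@](C)(B2OC(C)(C)C(C)(C)O2)/C=C/C
F3 | step 12 | acyclic dienol (C8 tertiary allylic alcohol bearing (E)-propenyl, C1 vinyl, O4 and O6 triethylsilyl ethers) | C=C[C@@]1(C)CC[C@@](O[Si](CC)(CC)CC)(C(C)C)[C@@H]1[C@@H](O[Si](CC)(CC)CC)C[C@@](C)(O)/C=C/C
F4 | step 2 | 2-chloro-1-[(1R,2R,5R)-5-ethenyl-2-hydroxy-5-methyl-2-(propan-2-yl)cyclopentyl]ethan-1-one | C=C[C@@]1(C)CC[C@@](O)(C(C)C)[C@@H]1C(=O)CCl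
F5 | step 4 | O6-triethylsilyl ether of 9 | C=C[C@@]1(C)CCC(=O)[C@@H]1[C@@H](O[Si](CC)(CC)CC)CCl
F6 | step 4 | O6-triethylsilyl ether of 10 | C=C[C@@]1(C)CC[C@@](O)(C(C)C)[C@@H]1[C@@H](O[Si](CC)(CC)CC)CCl
F7 | step 9 | ynone (C8 ketone) corresponding to 20 | CC(=O)C#C[C@@]1(C)CC[C@@](O[Si](CC)(CC)CC)(C(C)C)[C@@H]1[C@@H](O[Si](CC)(CC)CC)CB1OC(C)(C)C(C)(C)O1
A1 | alternative 1 | 2,5-dimethylfuran | Cc1ccc(C)o1
A2 | alternative 1 | 1,1,3-trichloroacetone | ClCC(=O)C(Cl)Cl
A3 | alternative 1 | meso-1,5-dimethyl-8-oxabicyclo[3.2.1]oct-6-en-3-one | C[C@]12CC(=O)C[C@](C)(O1)C=C2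
A4 | alternative 2 | diisobutyl[(Z)-2-(trimethylsilyl)ethenyl]aluminium | CC(C)C[Al](CC(C)C)/C=C\[Si](C)(C)C
A5 | alternative 2 | 2-(2-methyl-1,3-dioxolan-2-yl)acetaldehyde | CC1(CC=O)OCCO1
A6 | alternative 2 | anti-aldol cyclopentanone with (Z)-2-(trimethylsilyl)ethenyl at C1 and the ketal-bearing carbinol chain at C5 | C[Si](C)(C)/C=C\[C@@]1(C)CCC(=O)[C@@H]1[C@@H](O)CC2(C)OCCO2
A7 | alternative 3 | dienyl bromide aldehyde ((Z)-3-(bromomethyl)buta-1,3-dienyl arm on C1, C6 aldehyde on C5, free C4 carbinol) | BrCC(=C)/C=C\[C@@]1(C)CC[C@@](O)(C(C)C)[C@@H]1C=O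
A8 | alternative 3 | 8-methylidene hydroazulene diol (hydroxyls at C4 and C6, route numbering) | O[C@H]2CC(=C)C=C[C@@]3(C)CC[C@@](O)(C(C)C)[C@H]23
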